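- Early on, the fractions of X lost looked unlike: at 8.00 min the larch run had lost 30.0% of its charge and the maple run 19.5%, yet fraction lost times charge came to 0.0840 M and 0.0858 M.

| setting | larch | maple | flask |
|---|---|---|---|
| X | 0.28 M | 0.44 M | 0.20 M |
| D | 22 mM (held) | 22 mM (held) | 22 mM (held) |
| Q | 4 mM | 4 mM | 4.00 mM |
| remark | run made earlier | run made earlier |  |
| time |  |  | 25 min |

- larch (time / min: E / %, X / %): 1.33: 1.1, 92.3; 4.00: 1.5, 81.1; 8.00: 4.1, 70.0; 10.0: 5.1, 65.9; 15.0: 11.1, 57.4; 20.0: 15.3, 49.7; 25.0: 20.2, 43.2
- maple (time / min: E / %, X / %): 2.00: 0.7, 93.5; 3.00: 0.5, 90.7; 5.00: 1.3, 86.0; 8.00: 2.2, 80.5; 10.0: 3.5, 78.4; 15.0: 5.2, 73.0; 25.0: 13.2, 64.1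

(standard deviation of a reading: 0.5 percentage points)

- X is a solid; its amount is given per volume of the solution
- at the start none of G is dissolved
- steps thought possible: D <-> G; J + G -> E; G + E -> Z; G + Q -> L; X <-> J
- at the start none of X is in solution

- the E standing at 25 min, as a percentage of the X charged
- concentration of G in solution at 25 min, in percent of saturation

- So I read the dissolving of solid X to J as zero order in the amount of solid, and took the mean of that product at 25 min, 0.159 M; with the flask's charge, the fraction of X left came to 20.7%.
- E, made from J and G, behaved alike: its fraction times charge read 0.0566 M in larch and 0.0581 M in maple, so I carried their mean, 0.0573 M, as the charge product of E: the fraction of the charge found as E, multiplied by the charge.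
- Divided by the flask's charge, it gave me 28.7%.
- The weak link was the flask's charge, lower than larch's, since the product needs solid standing to the end; I forged it again from the fraction left, 20.7%, which is above zero, so my number stood.
- The forecast, slightly below my figure, gave 28.3% for E, between 26.3% and 30.3%, and 80% for G, between 55% and 96%, “though this is poorly determined”.
- The flask gave 28.6% of E, inside that range, and 50.4% for G, below its low end.

    D ⇌ G, rate k1*(csat - [G]) (kL = 0.290 /min)
    J + G → E (k = 2.70 /M/min)
    G + E → Z (k = 0.390 /M/min)
    G + Q → L (k = 3.80 /M/min)
    X ⇌ J, rate k5*(cs5 - [J]) while solid is left; crystals form when [J] > cs5 (solubility = 0.120 M, k = 0.140 /min)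

- The charge product, divided by the 0.34 M of X in the neighbour flask, gives 16.9%, and that neighbour stands at 16.8% of E, with G at 0.0111 M as in the flask. In the flask itself, E is held down by two things acting together, the drag of the transfer of D to G and the low solubility of J. Run without the drag, the flask reaches 45.7% of E; run without the solubility limit, it reaches 40.6%.

(All runs stem from a simulated flask from invented constants.)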